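**Assumptions (one line each)**
- The target is the C2-symmetric exo,exo furofuran, (1R,3aS,4R,6aS). Working from the SMILES, both aryl groups are cis to the ring-fusion H atoms. The compound is the 4-O-demethyl analogue of the (–)-yangambin series.
- The facial selectivity of the Evans-imide enolate dimerisation follows that of Evans alkylation, so the (S)-4-benzyl auxiliary gives (S,S). If the opposite diastereomer forms, use the (R)-auxiliary.

**Retrosynthesis**
- Target ← statistical mono-O-methylation of (–)-syringaresinol (8).
- 8 ← double Friedel–Crafts C-arylation of the cis-fused bis-lactol (6) with 2,6-dimethoxyphenol. Attack on the convex face sets both aryl-bearing carbons exo.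
- 6 ← DIBAL reduction of the C2-symmetric cis-fused dilactone (5).
- 5 ← debenzylation and double lactonisation of the (S,S)-bis-imide (4). Both tetrahydrofuran-type rings (as lactones) are formed here, cis-fused.
- 4 ← oxidative homo-coupling of the Evans imide enolate of 3 (1 → 3). This C–C bond sets both ring-fusion stereocentres.

**Step 1**
Reactants: 1 (3-(benzyloxy)propanoic acid); 2 ((S)-4-benzyl-1,3-oxazolidin-2-one)
Product: 3 ((S)-4-benzyl-3-[3-(benzyloxy)propanoyl]oxazolidin-2-one)
Conditions: PivCl, Et3N, LiCl, THF, 0 °C → rt
Reagents that add atoms: none (the pivaloyl group is lost as pivalic acid)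
Why: The acid is activated as a mixed anhydride and the auxiliary is N-acylated. No new stereocentre is formed.

**Step 2**
Reactants: 3 (2 equiv)
Product: 4 ((S,S)-bis-imide, the C2-symmetric threo dimer)
Conditions: NaHMDS, THF, –78 °C, 30 min; then Fe(acac)3, –78 → 0 °C; separate the minor diastereomers by chromatography
Reagents that add atoms: none (the oxidant only removes 2 H)
Why: This is an oxidative enolate homo-coupling. The chelated Z-sodium enolate is attacked anti to the benzyl group, giving (S) at each α-carbon and the C2-symmetric (2S,3S) dimer as the major diastereomer.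

**Step 3**
Reactants: 4
Product: 5 ((3aS,6aS)-tetrahydrofuro[3,4-c]furan-1,4-dione, the cis-fused dilactone); (S)-4-benzyl-oxazolidinone 2 is recovered
Conditions: H2 (1 atm), 10% Pd/C, EtOAc, rt; then DBU (10 mol %), toluene, 60 °C
Reagents that add atoms: none
Why: Hydrogenolysis frees both primary alcohols. Each then attacks the imide on the adjacent carbon (5-exo acyl transfer), forming a γ-lactone and releasing the auxiliary. Only the threo (S,S) diastereomer can close to the cis-fused bicycle, so this step also purges stereoisomers. No stereocentre is touched.

**Step 4**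
Reactants: 5
Product: 6 (cis-fused bis-lactol, anomeric mixture)
Conditions: DIBAL-H (2.3 equiv), CH2Cl2, –78 °C, 1 h; Rochelle-salt work-up; use the crude product immediately
Reagents that add atoms: none (only H is added)
Why: Lactone-to-lactol DIBAL reduction stops at the hemiacetal at –78 °C. The d and e stereocentres are unchanged, and the anomeric centres are erased in the next step.

**Step 5**
Reactants: 6; 7 (2,6-dimethoxyphenol)
Product: 8 ((–)-syringaresinol, exo,exo)
Conditions: 7 (2.6 equiv), BF3·OEt2 (3 equiv), CH2Cl2, –30 °C → rt
Reagents that add atoms: 2,6-dimethoxyphenol, COc1cccc(OC)c1O (supplies the two aryl groups)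
Why: This is an oxocarbenium-type Friedel–Crafts C-arylation. The phenol reacts at the position para to OH, which gives the 4-hydroxy-3,5-dimethoxyphenyl group directly. Attack occurs on the convex face of the cis-fused bicyclic oxocarbenium, placing the aryl exo. Reversible benzylic ionisation under the Lewis acid funnels any endo isomer to the exo,exo thermodynamic product.

**Step 6**
Reactants: 8; 9 (MeI)
Product: 10 (target)
Conditions: MeI (1.0 equiv), K2CO3 (1.0 equiv), DMF, 0 °C → rt; chromatograph to separate from unreacted 8 and the bis-methyl ether, and recycle 8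
Reagents that add atoms: iodomethane, CI
Why: Williamson O-methylation of one of the two identical phenols is statistical. No stereocentre is involved, and the benzylic ethers are stable to mild base.

**Checks**
- Formulae: 1 + 2 → 3 + H2O. 2 × 3 − 2H → 4 (C40H40N2O8). 4 + 2H2 → 5 (C6H6O4) + 2 toluene + 2 × 2. 5 + 4H → 6 (C6H10O4). 6 + 2 ArH (C8H10O3) − 2H2O → 8 (C22H26O8). 8 + MeI − HI → 10 (C23H28O8). All atoms are accounted for.
- Functional-group survival: the benzyl ethers are removed only in step 3. The imide survives the Fe(III) coupling. The aryl OMe groups and the phenol are untouched in steps 4–6.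
- Stereocentres: d and e are set in step 2 and never change. a and h are set in step 5. The last product matches the target SMILES.

**Compound list**
1 | 3-(benzyloxy)propanoic acid | OC(=O)CCOCc1ccccc1 | starting material
2 | (S)-4-benzyl-1,3-oxazolidin-2-one | O=C1OC[C@H](Cc2ccccc2)N1 | starting material
3 | (S)-4-benzyl-3-[3-(benzyloxy)propanoyl]oxazolidin-2-one | O=C1OC[C@H](Cc2ccccc2)N1C(=O)CCOCc1ccccc1 | intermediate
4 | (2S,3S)-2,3-bis(benzyloxymethyl)succinyl bis-[(S)-4-benzyloxazolidinone] | O=C1OC[C@H](Cc2ccccc2)N1C(=O)[C@H](COCc1ccccc1)[C@@H](COCc1ccccc1)C(=O)N1[C@@H](Cc2ccccc2)COC1=O | intermediate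
5 | (3aS,6aS)-tetrahydrofuro[3,4-c]furan-1,4-dione | O=C2OC[C@@H]3[C@H]2COC3=O | intermediate
6 | cis-fused bis-lactol (anomeric mixture) | OC1OC[C@@H]2[C@H]1COC2O | intermediate
7 | 2,6-dimethoxyphenol | COc1cccc(OC)c1O | starting material
8 | (–)-syringaresinol | COc1cc([C@@H]2OC[C@@H]3[C@H]2CO[C@H]3c2cc(OC)c(O)c(OC)c2)cc(OC)c1O | intermediate
9 | iodomethane | CI | starting material (reagent)
10 | target | COc1cc([C@@H]2OC[C@@H]3[C@H]2CO[C@H]3c2cc(OC)c(OC)c(OC)c2)cc(OC)c1O | target

**Total steps:** 6. **Longest linear sequence:** 6 (1 → 3 → 4 → 5 → 6 → 8 → 10).

**Three steps most likely to fail**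
1. **Step 2, oxidative dimerisation.** The dr or yield may be poor, or β-elimination of BnO⁻ may compete. Fallback (different approach): make racemic 5 by double hydroxymethylation or oxidative coupling of an achiral succinate-type precursor, then resolve 5 by chiral preparative HPLC.
2. **Step 5, double Friedel–Crafts.** Possible problems are O- rather than C-arylation, endo aryl products, or epimerisation of d/e through the ring-opened dialdehyde. Fallback (different approach): add 4-BnO-3,5-dimethoxyphenyllithium to 5 to give the bis-hemiketal, reduce with Et3SiH/BF3, epimerise to exo,exo with TsOH, then hydrogenolyse the benzyl ethers.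
3. **Step 6, statistical mono-methylation.** Yield is limited to about 40–50%. Fallback (different approach): desymmetrise earlier. Mono-reduce 5 with DIBAL (0.9 equiv), run the Friedel–Crafts with 7, methylate that phenol, re-reduce the second lactone with DIBAL, and run a second Friedel–Crafts with 7 (8 steps in total).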